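Slowness is not what the dusk readings show: target stands at 12.7% after 40.0 min and at 12.0% after 240 min, while the winter flask, with 2 mM of capture agent against 3.95 mM, has passed that level by 8.00 min. In the reactions considered, starting material binds free enzyme as first complex, which releases first product and leaves loaded enzyme. Loaded enzyme takes second substrate into second complex, which gives target and free enzyme again. Loaded enzyme can also meet capture agent and become trapped intermediate, or meet first product and become spent catalyst.

| flask | starting material | second substrate | capture agent | free enzyme | remark | time |
|---|---|---|---|---|---|---|
| dusk | 0.079 M | 0.0948 M | 3.95 mM | 16 µM | the very flask that is asked about, followed so far |  |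
| winter | 0.079 M | 0.0948 M | 2 mM | 16 µM | run made earlier |  |
| flask | 0.079 M | 0.0948 M | 3.95 mM | 16 µM |  | 6.0 h |

| dusk: time / min | dusk: target / % | winter: time / min | winter: target / % |
|---|---|---|---|
| 40.0 | 12.7 | 3.00 | 5.4 |
| 80.0 | 12.1 | 8.00 | 13.4 |
| 120 | 12.8 | 15.0 | 18.1 |
| 180 | 12.4 | 25.0 | 22.5 |
| 240 | 12.0 | 30.0 | 22.5 |

(scatter of a reading: 0.5 percentage points)

- violet: at 6.0 h add free enzyme, 50.0% of the amount charged, then wait 2.0 h
- red: change nothing and wait 2.0 h more
- grey: at 6.0 h take out 90% of the target then present, then wait 2.0 h
- amber: at 6.0 h add second substrate, 100% of the amount charged, then wait 2.0 h

- what is taken out of target is counted as made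
- reactions considered so far: first complex <-> loaded enzyme + first product; loaded enzyme + first product -> spent catalyst; second substrate + loaded enzyme <-> second complex; starting material + free enzyme <-> first complex; second complex -> free enzyme + target; loaded enzyme + capture agent -> trapped intermediate
- additions bring no volume worth counting

* target, in percent of the starting material first charged, at 6.0 h
* the remedy with the largest gain of target, or "none" below 2 percentage points (violet / red / grey / amber / none)
* target present, with what was taken out counted in, in percent of the starting material first charged, after red
* target present, with what was taken out counted in, in percent of the starting material first charged, after amber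

My reckoning treats loaded enzyme as a fork. Let B be second substrate, B* its charge, T capture agent, C the enzyme charge and P the target made. The selectivity factor S is then the odds of the target branch over the trap at equal B and T, so each enzyme trapped comes with S·B/T of target. Capture agent loses 0.405% of its charge even if every enzyme is trapped, so T stays put, but B falls as P grows. A plateau read as full trapping then gives S = (T/C)·ln(B*/(B*−P)). Even odds, S = 1, are the zero of the scale, and they give 0.485% of target in the dusk recipe.

The first way uses the dusk mean, 12.4%, which gives a selectivity factor of 26.9. The second way reads the last winter readings, mean 22.5%, as a plateau, which gives 26.0. Returned to the dusk recipe, that winter value predicts 12.0%, within one scatter of the dusk mean. A plain inverse proportion to capture agent predicts 11.4%, which misses by more than the scatter. That proportion is the one that cheats: it holds B constant, yet winter spent 18.8% of its second substrate against 10.3% in dusk.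

So I commit to 12.4% at 6.0 h. With the enzyme trapped, red, grey and amber gain nothing on this reckoning. Violet brings fresh enzyme to the remaining B and gains 5.7 percentage points, above the margin.

The forecast reads 12.4%, violet, 12.4% after red and 12.4% after amber: “Only fresh enzyme helps”.

The flask gives 12.5% at 6.0 h, 12.5% after red and 12.5% after amber, and violet gains 5.8 points.

    first complex ⇌ loaded enzyme + first product (K = 0.0790 M, k = 4.10 s⁻¹)
    loaded enzyme + first product → spent catalyst (k = 0.00310 M⁻¹ s⁻¹)
    second substrate + loaded enzyme ⇌ second complex (K = 110 M⁻¹, k = 15000 M⁻¹ s⁻¹)
    starting material + free enzyme ⇌ first complex (K = 47.0 M⁻¹, k = 13000 M⁻¹ s⁻¹)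
    second complex → free enzyme + target (k = 5.90 s⁻¹)
    loaded enzyme + capture agent → trapped intermediate (k = 23.0 M⁻¹ s⁻¹)

The step from second complex to free enzyme and target has half its turnover behind it by 3.52 min, far earlier than the 6.0 h asked about. Trapped intermediate holds >99.9% of the catalyst at 180 min, while 90% of second substrate remains at 360 min. Read from this result, S is 27.1. Carried with 26.9 to the neighbouring flask, which has 0.20 M of starting material, S gives 4.90%, and that neighbouring flask stands at 4.93%.

All runs stem from a simulated flask from invented constants; scatter was added.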